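The pitfall here is to watch target sink in the cold blue run, from 14.8 % to 11.4 %, and conclude that heat must cost target.

| flask | starting material | reagent | free catalyst | temperature | remark | time |
|---|---|---|---|---|---|---|
| blue | 0.079 M | 0.013 M (fed, over 20 min) | 10 mM | 15 °C | run made earlier; the fed solution adds 0.50 times the starting volume |  |
| green | 0.079 M | 0.046 M (fed, over 20 min) | 10 mM | 35 °C | run made earlier; the fed solution adds 0.50 times the starting volume |  |
| violet | 0.079 M | 0.0553 M (fed, over 20 min) | 9.5 mM | 15 °C | run made earlier; the fed solution adds 0.50 times the starting volume |  |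
| east | 0.079 M | 0.0150 M (fed, over 12 min) | 6.0 mM | 20 °C | the fed solution adds 0.50 times the starting volume | 80 min |
| south-west | 0.079 M | 0.0553 M (fed, over 20 min) | 10 mM | 40 °C | the fed solution adds 0.50 times the starting volume | 80 min |
| north-west | 0.079 M | 0.0553 M (fed, over 20 min) | 10 mM | 20 °C | the fed solution adds 0.50 times the starting volume | 80 min |
| north | 0.079 M | 0.0553 M (fed, over 20 min) | 10 mM | 50 °C | the fed solution adds 0.50 times the starting volume | 80 min |

| run | time / min | target / % | starting material / % |
|---|---|---|---|
| blue | 15.0 | 11.4 | 85.1 |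
| blue | 30.0 | 14.8 | 76.9 |
| blue | 50.0 | 13.5 | 73.7 |
| blue | 60.0 | 12.3 | 73.3 |
| blue | 80.0 | 11.4 | 71.8 |
| green | 8.00 | 20.3 | 73.4 |
| green | 15.0 | 34.9 | 55.6 |
| green | 25.0 | 45.4 | 39.0 |
| green | 30.0 | 45.0 | 34.7 |
| green | 40.0 | 44.6 | 31.2 |
| violet | 6.00 | 10.4 | 88.9 |
| violet | 12.0 | 15.2 | 83.9 |
| violet | 25.0 | 22.8 | 74.0 |
| violet | 40.0 | 29.3 | 66.1 |
| violet | 80.0 | 41.3 | 46.6 |

(scatter of a reading: 0.3 percentage points)

- amounts are per litre of the starting volume; all of the dose is in the solution fed
- the numbers in the tables scatter with a standard deviation of 0.3 percentage points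

- the flasks put in order of amount of target, in percent of the starting material charged, best first, at 80 min (east / south-west / north-west / north)
- the amount of target, in percent of the starting material charged of the flask you put first, at 80 min
- the amount of target, in percent of the starting material charged of the flask you put last, at 80 min

The kept share q is target late in the run divided by the reagent dose, both in percent of starting material, taking one product per reagent. Green, drifting from 45.4 % to 44.6 % after its feed, has q = 76.6 % at 35 °C. Blue has 69.3 % at 15 °C, so green kept more; green also had the larger dose, and we assume that temperature made the difference. Blue was still sinking, so we take this slope as a gentle one.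

We let the odds of lost to kept change by the same factor per degree. The kept share of north, target over dose at its temperature, is then 81.2 %. For south-west we reckon 78.2 %, and for east and north-west 71.2 %. With a dose of 70.0 %, we expect 56.9 % in north, 54.8 % in south-west and 49.9 % in north-west. That last figure assumes its reagent is used up, which violet, still climbing at 41.3 %, leaves open. For east, with a dose of 19.0 %, we expect 13.5 %.

The forecast reads south-west > north > north-west > east, from 51 % down to 14 %, saying of north: “At 50 °C, selectivity is poorer”. The flasks give north > south-west > north-west > east, with 57.9 %, 55.1 %, 49.9 % and 13.1 %.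

    starting material + free catalyst → catalyst intermediate A (k = 0.297 L mol⁻¹ s⁻¹, Ea = 36.0 kJ mol⁻¹)
    catalyst intermediate A → catalyst intermediate B (k = 1.27 s⁻¹, Ea = 65.0 kJ mol⁻¹)
    reagent + catalyst intermediate B → catalyst intermediate C (k = 45.3 L mol⁻¹ s⁻¹, Ea = 51.0 kJ mol⁻¹)
    catalyst intermediate C ⇌ free catalyst + target (K = 0.850 M, k = 0.980 s⁻¹, Ea = 60.0 kJ mol⁻¹, ΔH = 0 kJ mol⁻¹)
    target ⇌ isomer of the product (K = 0.482, k = 2.35 × 10⁻⁴ s⁻¹, Ea = 80.0 kJ mol⁻¹, ΔH = −22.0 kJ mol⁻¹)
    free catalyst ⇌ dormant form (K = 7.82, k = 0.0568 s⁻¹, Ea = 67.0 kJ mol⁻¹, ΔH = −21.0 kJ mol⁻¹)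
    catalyst intermediate A → spent catalyst (k = 0.00474 s⁻¹, Ea = 89.0 kJ mol⁻¹)
    (constants at 20 °C)

In north, the mid-point of the making of catalyst intermediate B came at 9.76 min, earlier than the end of the feed at 20 min, and at 80 min reagent, the limiting reagent, stood at 0 % of its charge, with catalyst intermediate B holding 94.0 % of the catalyst. Target and isomer of the product relaxed towards each other, by that step alone, with a half-life of 0.403 min, shorter than the run, and north ended under thermodynamic control at 57.9 % target against 12.1 % isomer, a kept share of 82.7 %. A further flask like north, with 0.13 M of starting material, has a dose of 42.5 %; our 81.2 % of that is 34.6 %, and the flask holds 35.2 %.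

(Readings and results come from a simulation for an exercise; scatter was added.)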